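(The constants used here are those of an exercise; no experiment stands behind them.)

I started from a neighbour: the tank larch took the same charge as the tank elm, with a shorter mean time.

    reagent + catalyst + left-handed substrate → catalyst + left-handed product (k1 = 63 L² mol⁻² s⁻¹)
    reagent + catalyst + right-handed substrate → catalyst + right-handed product (k2 = 38 L² mol⁻² s⁻¹)
    precatalyst ⇌ catalyst (K3 = 9.3, k3 = 0.0014 s⁻¹)
    2 reagent → homo dimer (k4 = 0.0027 L mol⁻¹ s⁻¹)

in all of them: left-handed substrate 0.18 M; precatalyst 0.1 mol%; right-handed substrate 0.18 M

| run | reagent | remark | time |
|---|---|---|---|
| larch | 1.10 equiv | one stirred flow tank at steady state, fed with the mixture as stated, mean residence time 30 min |  |
| elm | 1.10 equiv | a single well-mixed tank run continuously and read at steady state, 300 min in it on average |  |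
| ash | 1.10 equiv (fed, over 15.0 min) | a stirred flask in which reagent is dosed at a steady rate over 15.0 min without added volume, worked up at 30 min | 30 min |
| oak | 1.10 equiv | everything together in a closed stirred flask, run for 30 min | 30 min |

- catalyst is single-handed; left-handed substrate and right-handed substrate are mirror images of each other, charged as a racemate, each of them at the stated concentration
- two of one species on the left: rate k times its square, two consumed each time
- the stated concentrations are those of everything mixed, before any reaction; amounts are the same in each set-up
- the feed brings no volume worth counting
- run time (ash): 30 min

* the set-up with the highest amount of left-handed product at the outlet or at the end, in percent of the left-handed substrate and right-handed substrate together put in ("none" if the first two lie within 2 percentage points) (larch / elm / ash / oak / none)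
* amount of left-handed product at the outlet or at the end, in percent of the left-handed substrate and right-handed substrate together put in, larch
* amount of left-handed product at the outlet or at the end, in percent of the left-handed substrate and right-handed substrate together put in, elm
* amount of left-handed product at the outlet or at the end, in percent of the left-handed substrate and right-handed substrate together put in, ash
* amount of left-handed product at the outlet or at the end, in percent of the left-handed substrate and right-handed substrate together put in, oak

The two coupling steps share one reagent, so I wrote its balance. Reagent was 55.0% of both substrates together, so it was the limiting reagent. The selectivity factor was 1.66, so left-handed substrate went faster at equal amounts. But catalyst comes from precatalyst. From release, return and outflow I reckoned 87.2% of the loading as catalyst in elm.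

In a tank, a substrate keeps one part in one plus its count. The count is its rate constant times catalyst, reagent and mean time. I first let all reagent in elm couple. The left-handed count came to 1.58, which gave 30.6% left-handed product, counted on both substrates together. But that count needs standing reagent, 4.48% of its charge, and at that level I reckoned the dimer step at 3.87% of the same charge. Their sum was 8.35%. I call it the leak: the fraction of charged reagent that leaves a tank uncoupled, as reagent or as dimer. Taking the leak off gave me 28.1% for elm, and my reckoning stopped there.

The forecast gave 20.1% for larch, 28.8% for elm, 25.6% for ash and 20.6% for oak. It put elm first and said “dosing comes second by avoiding the early dimer loss”. My elm figure stood below its figure.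

The simulation gave 20.1% for larch, 28.8% for elm, 24.2% for ash and 20.3% for oak, with elm first. In elm the coupling steps ran with left-handed substrate standing at 42.4% of its charge, and that reading, with my reckoned catalyst share, put the leak at 6.71%. In larch the dimer step ran beside them while reagent stood at 25.1% of its charge, which puts the leak at 37.2%, more than in elm, and left-handed product there reached 20.1%.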